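**Retrosynthetic overview**
1. The target is 8,14-secoursa-8(26),13-dien-3β-ol. The C8 methylene comes from a C8 ketone, and the C11–C12 bond is cut into AB sulfone 17 and DE allylic bromide 36 (sulfone alkylation, then desulfonylation).
2. The strategy rests on ring B: its contiguous centres C5, C10 and C9, with oxygenated C8 beside them, have the pattern of an endo adduct between a C5–C8 silyloxydiene and an (E)-C9=C10 β-methyl enoate tethered through C1–C4 of ring A. One intramolecular Diels–Alder reaction of triene 12 therefore closes rings A and B together.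
3. Triene 12 comes from methyl geranate: selective ozonolysis, iridium-catalysed tert-prenylation (sets C3), then vinyl → enal → dienol silyl ether.
4. DE part: ring E enone by enantioselective Michael/aldol annulation (sets C17); ring D by a tether-controlled intramolecular Michael addition of a β-keto ester (C18 cis); enol triflate methylation (C27) and a thermodynamically controlled C20 methyl.
5. Ring order: A and B together (step 8), E (step 14), D (step 17); the halves are joined in step 24.

Key step: step 8

Remark: atoms carry ursane numbers (C23/C24 on C4, C25 on C10, C26 the exocyclic methylene carbon, C27 on C14, C28 on C17, C29 on C19, C30 on C20); the sulfone-bearing C11 of 37 and 38 is a mixture of epimers that is erased in step 25.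

**Route**

Step 1
Reactants: 1 methyl geranate
Product: 3 methyl (2E)-3-methyl-6-oxohex-2-enoate, via secondary ozonide 2 (not isolated)
Conditions: O3 (1.0 equiv, indicator dye), CH2Cl2, −78 °C; then Me2S, −78 °C → rt
Reagents that add atoms: ozone, [O-][O+]=O
Why: Chemoselective ozonolysis: ozone attacks the electron-rich trisubstituted C6=C7 bond far faster than the conjugated enoate, and reductive work-up of the ozonide gives the aldehyde that becomes C3.

Step 2
Reactants: 3 methyl (2E)-3-methyl-6-oxohex-2-enoate; 4 3-methylbuta-1,2-diene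
Product: 5 methyl (2E,6S)-6-hydroxy-3,7,7-trimethylnona-2,8-dienoate
Conditions: [Ir(cod)Cl]2 (2.5 mol %), SEGPHOS (5 mol %), 4-cyano-3-nitrobenzoic acid (10 mol %), Cs2CO3 (20 mol %), i-PrOH (2 equiv), toluene, 60 °C
Reagents that add atoms: none
Why: Iridium-catalysed transfer-hydrogenative carbonyl tert-prenylation (reverse prenylation): the allene is hydrometalated to a 1,1-dimethylallyl iridium species that adds to the aldehyde through a closed chair transition state, and the ligand enantiomer is chosen so that the carbinol (C3) is S; isopropanol is the terminal reductant and the trisubstituted enoate is inert.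

Step 3
Reactants: 5 methyl (2E,6S)-6-hydroxy-3,7,7-trimethylnona-2,8-dienoate
Product: 6 methyl (2E,6S)-6-(tert-butyldimethylsilyloxy)-3,7,7-trimethylnona-2,8-dienoate
Conditions: TBSOTf, 2,6-lutidine, CH2Cl2, −78 → 0 °C
Reagents that add atoms: tert-butyldimethylsilyl triflate, CC(C)(C)[Si](C)(C)OS(=O)(=O)C(F)(F)F
Why: Silyl ether formation; the hindered neopentyl-type secondary alcohol needs the silyl triflate.

Step 4
Reactants: 6 methyl (2E,6S)-6-(tert-butyldimethylsilyloxy)-3,7,7-trimethylnona-2,8-dienoate
Product: 8 methyl (2E,6S)-6-(tert-butyldimethylsilyloxy)-9-hydroxy-3,7,7-trimethylnon-2-enoate, via alkylborane 7 (not isolated)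
Conditions: 9-BBN, THF, 0 °C → rt; then 30% H2O2, aq. NaOAc, 0 °C
Reagents that add atoms: hydrogen peroxide, OO
Why: Anti-Markovnikov hydroboration–oxidation: 9-BBN adds only to the monosubstituted vinyl group, and the buffered oxidation spares the methyl ester.

Step 5
Reactants: 8 methyl (2E,6S)-6-(tert-butyldimethylsilyloxy)-9-hydroxy-3,7,7-trimethylnon-2-enoate
Product: 9 methyl (2E,6S)-6-(tert-butyldimethylsilyloxy)-3,7,7-trimethyl-9-oxonon-2-enoate
Conditions: Dess–Martin periodinane, pyridine, CH2Cl2, 0 °C → rt
Reagents that add atoms: none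
Why: Dess–Martin oxidation of the primary alcohol to the aldehyde under neutral conditions.

Step 6
Reactants: 9 methyl (2E,6S)-6-(tert-butyldimethylsilyloxy)-3,7,7-trimethyl-9-oxonon-2-enoate; 10 (triphenylphosphoranylidene)acetaldehyde
Product: 11 methyl (2E,6S,9E)-6-(tert-butyldimethylsilyloxy)-3,7,7-trimethyl-11-oxoundeca-2,9-dienoate
Conditions: toluene, 80 °C, slow addition of 10
Reagents that add atoms: none
Why: Wittig olefination with the stabilised formylmethylene ylide should give the (E)-enal; slow addition limits a second homologation of the product.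

Step 7
Reactants: 11 methyl (2E,6S,9E)-6-(tert-butyldimethylsilyloxy)-3,7,7-trimethyl-11-oxoundeca-2,9-dienoate
Product: 12 methyl (2E,6S,8E,10E)-6-(tert-butyldimethylsilyloxy)-3,7,7-trimethyl-11-(triethylsilyloxy)undeca-2,8,10-trienoate
Conditions: TESOTf, Et3N, Et2O, −78 → 0 °C; non-aqueous work-up, used at once
Reagents that add atoms: triethylsilyl triflate, CC[Si](CC)(CC)OS(=O)(=O)C(F)(F)F
Why: Silyl dienol ether formation by soft enolisation: O-silylation of the s-trans enal and γ-deprotonation by Et3N should give the (1E,3E)-1-silyloxydiene, the new C5=C6 bond being E because of the quaternary C4.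

Step 8
Reactants: 12 methyl (2E,6S,8E,10E)-6-(tert-butyldimethylsilyloxy)-3,7,7-trimethyl-11-(triethylsilyloxy)undeca-2,8,10-trienoate
Product: 13 trans-fused Δ6-octalin ester (3β-OTBS; 5α-H; 8β-OTES; 9β-CO2Me; 10β-Me)
Conditions: toluene (0.01 M), BHT, N,O-bis(trimethylsilyl)acetamide (5 mol %), sealed tube, 170 °C
Reagents that add atoms: none
Why: Concerted suprafacial [4+2] cycloaddition, a type 1 intramolecular Diels–Alder reaction of a 1,7,9-decatrienoate: the nucleophilic diene terminus C5 bonds to the enoate β-carbon C10 and the silyloxy-bearing C8 to the α-carbon C9, the electronically matched pairing that the C1–C4 tether also enforces. Ring B closes as the six-membered cyclohexene (C6=C7) of the cycloaddition itself, and ring A closes as a six-membered carbocycle through the four-atom tether in a chair-like array with the tether anti and the ester endo, the gem-dimethyl group at C4 favouring the folded conformer. The E enoate puts the C10 methyl cis to the C11 ester (C10 and C9); the tether-anti transition state with the E C5=C6 bond puts H-5 trans to the C10 methyl (C5, trans ring fusion); the E dienol ether and the endo ester put the C8 silyloxy group cis to the ester (C8). The absolute sense comes from C3 (step 2), whose bulky silyloxy group should sit equatorial in the chair-like tether, so that the diene reaches only one face of the enoate. The step needs endo (trans-fused) over exo (cis-fused) selectivity and facial selectivity; the three E double bonds, the equatorial C3 substituent and the endo preference of the conjugating ester should secure them, while dilution, a radical inhibitor and an acid scavenger protect the dienol silyl ether at the temperature that the trisubstituted dienophile demands.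

Step 9
Reactants: 13 trans-fused Δ6-octalin ester
Product: 14 trans-decalin ester (3β-OTBS; 8β-OTES; 9β-CO2Me)
Conditions: H2 (3 atm), 5% Rh/Al2O3, EtOAc, rt
Reagents that add atoms: none
Why: Heterogeneous hydrogenation of the cis-disubstituted C6=C7 bond; rhodium on alumina is chosen to avoid hydrogenolysis of the allylic C8–O bond, and no stereocentre is formed.

Step 10
Reactants: 14 trans-decalin ester
Product: 15 trans-decalin C11 carbinol (3β-OTBS; 8β-OTES; 9β-CH2OH)
Conditions: i-Bu2AlH (2.5 equiv), CH2Cl2, −78 → 0 °C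
Reagents that add atoms: none
Why: Hydride reduction of the ester to the primary alcohol; at low temperature the aluminium alkoxide should neither eliminate nor shift the β-silyloxy group.

Step 11
Reactants: 15 trans-decalin C11 carbinol
Product: 16 C11 phenyl sulfide
Conditions: PhSSPh, n-Bu3P, pyridine, 60 °C
Reagents that add atoms: diphenyl disulfide, c1ccc(SSc2ccccc2)cc1
Why: Phosphine/disulfide thioetherification (Mitsunobu-type): thiolate displaces the alkoxyphosphonium at the hindered primary carbon in an SN2 step.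

Step 12
Reactants: 16 C11 phenyl sulfide
Product: 17 C11 phenyl sulfone
Conditions: mCPBA (2.2 equiv), CH2Cl2, 0 °C
Reagents that add atoms: 3-chloroperbenzoic acid, OOC(=O)c1cccc(Cl)c1
Why: Peracid oxidation of sulfide to sulfone; no alkene is left in the molecule and both silyl ethers are stable.

Step 13
Reactants: 18 propanal; 19 methyl acrylate
Product: 22 methyl 4-methyl-5-oxopentanoate, via enamine 20 (not isolated), via adduct enamine 21 (not isolated)
Conditions: pyrrolidine (1.1 equiv), K2CO3, 0 °C; then 19, MeCN, reflux; then AcOH–H2O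
Reagents that add atoms: none
Why: Stork enamine Michael addition of the propanal enamine to the acrylate, then hydrolysis; the new centre is racemic and becomes the quaternary C17 in step 14.

Step 14
Reactants: 22 methyl 4-methyl-5-oxopentanoate; 23 pent-1-en-3-one
Product: 25 methyl 3-[(1R)-1,3-dimethyl-4-oxocyclohex-2-en-1-yl]propanoate, via keto aldehyde 24 (not isolated)
Conditions: N-(4-dodecylphenylsulfonyl)prolinamide (20 mol %, enantiomer giving 17R), ClCH2CH2Cl, rt; then p-TsOH·H2O (cat.), toluene, 80 °C
Reagents that add atoms: none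
Why: Amine-catalysed asymmetric Michael addition of the α-branched aldehyde (as its enamine) to the vinyl ketone sets the quaternary C17 under catalyst control, and acid-catalysed aldol condensation of the ethyl ketone onto the non-enolisable aldehyde closes ring E (Robinson annulation) with the C29 methyl already on the enone α-carbon.

Step 15
Reactants: 25 methyl 3-[(1R)-1,3-dimethyl-4-oxocyclohex-2-en-1-yl]propanoate
Product: 26 3-[(1R)-1,3-dimethyl-4-oxocyclohex-2-en-1-yl]propanoic acid
Conditions: LiOH, THF–H2O, rt; aq. HCl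
Reagents that add atoms: lithium hydroxide, [Li+].[OH-]
Why: Ester saponification; the enone has no epimerisable centre.

Step 16
Reactants: 26 3-[(1R)-1,3-dimethyl-4-oxocyclohex-2-en-1-yl]propanoic acid
Product: 29 methyl 5-[(1S)-1,3-dimethyl-4-oxocyclohex-2-en-1-yl]-3-oxopentanoate, via acyl imidazole 27 (not isolated), via acylmalonic half ester 28 (not isolated)
Conditions: carbonyldiimidazole, THF, rt; then Mg(O2CCH2CO2Me)2, THF, rt → 40 °C; aq. HCl
Reagents that add atoms: magnesium bis(methyl malonate), [Mg+2].COC(=O)CC(=O)[O-].COC(=O)CC(=O)[O-]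
Why: C-acylation of the magnesium malonate by the acyl imidazolide followed by decarboxylation (Claisen-type homologation) gives the β-keto ester (C13, C12) under neutral conditions that leave the enone alone; the descriptor changes only through the CIP ranking.

Step 17
Reactants: 29 methyl 5-[(1S)-1,3-dimethyl-4-oxocyclohex-2-en-1-yl]-3-oxopentanoate
Product: 30 cis-fused bicyclic diketo ester (17β-Me; 18β-H; 19β-Me; C14 and C20 ketones; C13 CO2Me, keto–enol mixture)
Conditions: Cs2CO3 (0.5 equiv), MeCN, rt → 50 °C
Reagents that add atoms: none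
Why: Intramolecular Michael addition (6-exo-trig) of the β-keto ester carbon C13 to C18 of the enone: the tether from C17 reaches only the face it sits on and attack must be axial, so ring D closes cis-fused (18-H cis to the C17 methyl); the C19 methyl, α to the C20 ketone, should equilibrate to the equatorial position, which is favoured because 1,2-allylic strain with the enolised ester keeps C19 pseudo-axial on ring D.

Step 18
Reactants: 30 cis-fused bicyclic diketo ester
Product: 31 C14 enol triflate
Conditions: Tf2O, i-Pr2NEt, CH2Cl2, −78 °C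
Reagents that add atoms: triflic anhydride, O=S(=O)(OS(=O)(=O)C(F)(F)F)C(F)(F)F
Why: Enol triflate formation at the far more acidic β-keto ester; the simple C20 ketone is not enolised by the amine base.

Step 19
Reactants: 31 C14 enol triflate
Product: 32 bicyclic enoate ketone (C13=C14 with C27 methyl; C20 ketone)
Conditions: MeB(OH)2, Pd(dppf)Cl2 (5 mol %), K2CO3, dioxane–H2O, 80 °C
Reagents that add atoms: methylboronic acid, CB(O)O
Why: Suzuki–Miyaura methylation of the β-triflyloxy enoate fixes the tetrasubstituted C13=C14 bond and its C27 methyl regiospecifically; the carbonate base keeps C19 at its thermodynamic configuration.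

Step 20
Reactants: 32 bicyclic enoate ketone
Product: 33 C20 methylene enoate
Conditions: Ph3PCH3Br, KOt-Bu, THF, 0 °C → rt
Reagents that add atoms: methyltriphenylphosphonium bromide, C[P+](c1ccccc1)(c1ccccc1)c1ccccc1.[Br-]
Why: Wittig methylenation of the ring E ketone brings in C30; the hindered conjugated ester does not react with the ylide.

Step 21
Reactants: 33 C20 methylene enoate
Product: 34 methyl ester of the DE acid (17β-Me; 18β-H; 19β-Me; 20α-Me)
Conditions: Mn(dpm)3 (10 mol %), PhSiH3, t-BuOOH, i-PrOH, rt
Reagents that add atoms: none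
Why: Manganese hydride hydrogen-atom-transfer hydrogenation: the 1,1-disubstituted C20=C30 bond gives a tertiary C20 radical that should take its hydrogen on the axial face, leaving the C30 methyl equatorial and trans to the C29 methyl (thermodynamic stereocontrol); the tetrasubstituted conjugated C13=C14 bond is too hindered to react.

Step 22
Reactants: 34 methyl ester of the DE acid
Product: 35 DE allylic alcohol (C12 OH)
Conditions: i-Bu2AlH (2.5 equiv), CH2Cl2, −78 → 0 °C
Reagents that add atoms: none
Why: 1,2-Reduction of the conjugated ester to the allylic alcohol by the aluminium hydride.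

Step 23
Reactants: 35 DE allylic alcohol
Product: 36 DE allylic bromide (C12 Br)
Conditions: CBr4, PPh3, CH2Cl2, 0 °C; used at once
Reagents that add atoms: carbon tetrabromide, BrC(Br)(Br)Br
Why: Appel bromination of the primary allylic alcohol under neutral conditions, without allylic transposition because the γ-carbon is fully substituted.

Step 24
Reactants: 17 C11 phenyl sulfone; 36 DE allylic bromide
Product: 38 AB–DE coupled C11 sulfone (both C11 epimers), via lithiated sulfone 37 (not isolated)
Conditions: n-BuLi (1.05 equiv), THF, −78 °C; then 36, DMPU, −78 → −20 °C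
Reagents that add atoms: none
Why: Alkylation of the α-sulfonyl carbanion with the primary allylic bromide (SN2; SN2' is blocked at the fully substituted C14) forms the C11–C12 bond.

Step 25
Reactants: 38 AB–DE coupled C11 sulfone
Product: 39 bis-silyl ether of the seco-triterpene (3β-OTBS; 8β-OTES; Δ13)
Conditions: 6% Na(Hg), Na2HPO4, MeOH–THF, −20 °C → rt
Reagents that add atoms: none
Why: Reductive desulfonylation by electron transfer; the sulfone is homoallylic, so the C13=C14 bond cannot migrate, and C11 becomes a methylene group.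

Step 26
Reactants: 39 bis-silyl ether of the seco-triterpene
Product: 40 C8 alcohol (3β-OTBS; 8β-OH)
Conditions: PPTS (0.2 equiv), MeOH–CH2Cl2, 0 °C → rt
Reagents that add atoms: none
Why: Acid-catalysed methanolysis removes the triethylsilyl ether selectively; the neopentyl tert-butyldimethylsilyl ether at C3 reacts far more slowly.

Step 27
Reactants: 40 C8 alcohol
Product: 41 C8 ketone (3β-OTBS)
Conditions: Dess–Martin periodinane, pyridine, CH2Cl2, rt
Reagents that add atoms: none
Why: Dess–Martin oxidation of the axial secondary alcohol; C9 keeps its equatorial side chain, which is also the thermodynamic arrangement.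

Step 28
Reactants: 41 C8 ketone
Product: 42 3-O-TBS ether of the target (C8=C26)
Conditions: Ph3PCH3Br, KOt-Bu, toluene, 90 °C
Reagents that add atoms: methyltriphenylphosphonium bromide, C[P+](c1ccccc1)(c1ccccc1)c1ccccc1.[Br-]
Why: Wittig methylenation of the hindered ketone with excess ylide; enolisation towards C9 cannot lower the purity because C9 already has its more stable configuration.

Step 29
Reactants: 42 3-O-TBS ether of the target
Product: 43 8,14-secoursa-8(26),13-dien-3β-ol (target)
Conditions: Bu4NF, THF, 60 °C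
Reagents that add atoms: none
Why: Fluoride cleavage of the hindered C3 silyl ether; both alkenes are inert.

**Compound list**
1 | methyl geranate, methyl (2E)-3,7-dimethylocta-2,6-dienoate | COC(=O)/C=C(\C)CCC=C(C)C | starting material
2 | secondary ozonide of 1 at C6=C7 | COC(=O)/C=C(\C)CCC1OOC(C)(C)O1 | intermediate
3 | methyl (2E)-3-methyl-6-oxohex-2-enoate | COC(=O)/C=C(\C)CCC=O | intermediate
4 | 3-methylbuta-1,2-diene | CC(C)=C=C | starting material
5 | methyl (2E,6S)-6-hydroxy-3,7,7-trimethylnona-2,8-dienoate | COC(=O)/C=C(\C)CC[C@H](O)C(C)(C)C=C | intermediate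
6 | methyl (2E,6S)-6-(tert-butyldimethylsilyloxy)-3,7,7-trimethylnona-2,8-dienoate | COC(=O)/C=C(\C)CC[C@H](O[Si](C)(C)C(C)(C)C)C(C)(C)C=C | intermediate
7 | B-alkyl-9-borabicyclo[3.3.1]nonane from 6 (boron on the terminal carbon) | COC(=O)/C=C(\C)CC[C@H](O[Si](C)(C)C(C)(C)C)C(C)(C)CCB1C2CCCC1CCC2 | intermediate
8 | methyl (2E,6S)-6-(tert-butyldimethylsilyloxy)-9-hydroxy-3,7,7-trimethylnon-2-enoate | COC(=O)/C=C(\C)CC[C@H](O[Si](C)(C)C(C)(C)C)C(C)(C)CCO | intermediate
9 | methyl (2E,6S)-6-(tert-butyldimethylsilyloxy)-3,7,7-trimethyl-9-oxonon-2-enoate | COC(=O)/C=C(\C)CC[C@H](O[Si](C)(C)C(C)(C)C)C(C)(C)CC=O | intermediate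
10 | (triphenylphosphoranylidene)acetaldehyde | O=CC=P(c1ccccc1)(c1ccccc1)c1ccccc1 | starting material
11 | methyl (2E,6S,9E)-6-(tert-butyldimethylsilyloxy)-3,7,7-trimethyl-11-oxoundeca-2,9-dienoate | COC(=O)/C=C(\C)CC[C@H](O[Si](C)(C)C(C)(C)C)C(C)(C)C/C=C/C=O | intermediate
12 | methyl (2E,6S,8E,10E)-6-(tert-butyldimethylsilyloxy)-3,7,7-trimethyl-11-(triethylsilyloxy)undeca-2,8,10-trienoate | COC(=O)/C=C(\C)CC[C@H](O[Si](C)(C)C(C)(C)C)C(C)(C)/C=C/C=C/O[Si](CC)(CC)CC | intermediate
13 | trans-fused Δ6-octalin ester: 3β-OTBS, 5α-H, 8β-OTES, 9β-CO2Me (C11), 10β-Me | CC[Si](CC)(CC)O[C@H]1C=C[C@H]2C(C)(C)[C@@H](O[Si](C)(C)C(C)(C)C)CC[C@]2(C)[C@H]1C(=O)OC | intermediate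
14 | trans-decalin ester: 3β-OTBS, 8β-OTES, 9β-CO2Me | CC[Si](CC)(CC)O[C@H]1CC[C@H]2C(C)(C)[C@@H](O[Si](C)(C)C(C)(C)C)CC[C@]2(C)[C@H]1C(=O)OC | intermediate
15 | trans-decalin C11 carbinol: 3β-OTBS, 8β-OTES, 9β-CH2OH | CC[Si](CC)(CC)O[C@H]1CC[C@H]2C(C)(C)[C@@H](O[Si](C)(C)C(C)(C)C)CC[C@]2(C)[C@H]1CO | intermediate
16 | C11 phenyl sulfide of 15 | CC[Si](CC)(CC)O[C@H]1CC[C@H]2C(C)(C)[C@@H](O[Si](C)(C)C(C)(C)C)CC[C@]2(C)[C@H]1CSc1ccccc1 | intermediate
17 | C11 phenyl sulfone | CC[Si](CC)(CC)O[C@H]1CC[C@H]2C(C)(C)[C@@H](O[Si](C)(C)C(C)(C)C)CC[C@]2(C)[C@H]1CS(=O)(=O)c1ccccc1 | intermediate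
18 | propanal | CCC=O | starting material
19 | methyl acrylate | C=CC(=O)OC | starting material
20 | 1-[(E)-prop-1-en-1-yl]pyrrolidine | C/C=C/N1CCCC1 | intermediate
21 | methyl 4-methyl-5-(pyrrolidin-1-yl)pent-4-enoate | COC(=O)CCC(C)=CN1CCCC1 | intermediate
22 | methyl 4-methyl-5-oxopentanoate (racemic) | COC(=O)CCC(C)C=O | intermediate
23 | pent-1-en-3-one (ethyl vinyl ketone) | CCC(=O)C=C | starting material
24 | methyl (4R)-4-formyl-4-methyl-7-oxononanoate | COC(=O)CC[C@](C)(C=O)CCC(=O)CC | intermediate
25 | methyl 3-[(1R)-1,3-dimethyl-4-oxocyclohex-2-en-1-yl]propanoate | O=C1CC[C@](C)(CCC(=O)OC)C=C1C | intermediate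
26 | 3-[(1R)-1,3-dimethyl-4-oxocyclohex-2-en-1-yl]propanoic acid | O=C1CC[C@](C)(CCC(=O)O)C=C1C | intermediate
27 | acyl imidazole of 26 | O=C1CC[C@](C)(CCC(=O)n2ccnc2)C=C1C | intermediate
28 | acylmalonic half ester (methyl hydrogen 2-acylmalonate, same C17 arrangement) | O=C1CC[C@](C)(CCC(=O)C(C(=O)O)C(=O)OC)C=C1C | intermediate
29 | methyl 5-[(1S)-1,3-dimethyl-4-oxocyclohex-2-en-1-yl]-3-oxopentanoate | O=C1CC[C@](C)(CCC(=O)CC(=O)OC)C=C1C | intermediate
30 | cis-fused methyl 4a,8-dimethyl-2,7-dioxodecahydronaphthalene-1-carboxylate: 17β-Me, 18β-H, 19β-Me, C13 unassigned | COC(=O)C1C(=O)CC[C@@]2(C)CCC(=O)[C@H](C)[C@@H]12 | intermediate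
31 | C14 enol triflate of 30 | COC(=O)C1=C(OS(=O)(=O)C(F)(F)F)CC[C@@]2(C)CCC(=O)[C@H](C)[C@@H]12 | intermediate
32 | bicyclic enoate ketone: C13=C14, C27 methyl, C20 ketone | COC(=O)C1=C(C)CC[C@@]2(C)CCC(=O)[C@H](C)[C@@H]12 | intermediate
33 | C20 methylene enoate | COC(=O)C1=C(C)CC[C@@]2(C)CCC(=C)[C@H](C)[C@@H]12 | intermediate
34 | DE methyl ester: 17β-Me, 18β-H, 19β-Me, 20α-Me, Δ13 | COC(=O)C1=C(C)CC[C@@]2(C)CC[C@@H](C)[C@H](C)[C@@H]12 | intermediate
35 | DE allylic alcohol (C12 OH) | OCC1=C(C)CC[C@@]2(C)CC[C@@H](C)[C@H](C)[C@@H]12 | intermediate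
36 | DE allylic bromide (C12 Br) | BrCC1=C(C)CC[C@@]2(C)CC[C@@H](C)[C@H](C)[C@@H]12 | intermediate
37 | C11-lithiated sulfone from 17 | CC[Si](CC)(CC)O[C@H]1CC[C@H]2C(C)(C)[C@@H](O[Si](C)(C)C(C)(C)C)CC[C@]2(C)[C@H]1C([Li])S(=O)(=O)c1ccccc1 | intermediate
38 | AB–DE coupled C11 sulfone, both C11 epimers | CC[Si](CC)(CC)O[C@H]1CC[C@H]2C(C)(C)[C@@H](O[Si](C)(C)C(C)(C)C)CC[C@]2(C)[C@H]1C(CC1=C(C)CC[C@@]2(C)CC[C@@H](C)[C@H](C)[C@@H]12)S(=O)(=O)c1ccccc1 | intermediate
39 | 3β-OTBS, 8β-OTES seco-triterpene (Δ13) | CC[Si](CC)(CC)O[C@H]1CC[C@H]2C(C)(C)[C@@H](O[Si](C)(C)C(C)(C)C)CC[C@]2(C)[C@H]1CCC1=C(C)CC[C@@]2(C)CC[C@@H](C)[C@H](C)[C@@H]12 | intermediate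
40 | 3β-OTBS, 8β-OH seco-triterpene | O[C@H]1CC[C@H]2C(C)(C)[C@@H](O[Si](C)(C)C(C)(C)C)CC[C@]2(C)[C@H]1CCC1=C(C)CC[C@@]2(C)CC[C@@H](C)[C@H](C)[C@@H]12 | intermediate
41 | 3β-OTBS C8 ketone | O=C1CC[C@H]2C(C)(C)[C@@H](O[Si](C)(C)C(C)(C)C)CC[C@]2(C)[C@H]1CCC1=C(C)CC[C@@]2(C)CC[C@@H](C)[C@H](C)[C@@H]12 | intermediate
42 | 3-O-TBS ether of the target | C=C1CC[C@H]2C(C)(C)[C@@H](O[Si](C)(C)C(C)(C)C)CC[C@]2(C)[C@H]1CCC1=C(C)CC[C@@]2(C)CC[C@@H](C)[C@H](C)[C@@H]12 | intermediate
43 | 8,14-secoursa-8(26),13-dien-3β-ol (CNP0210309.1) | C=C1CC[C@H]2C(C)(C)[C@@H](O)CC[C@]2(C)[C@H]1CCC1=C(C)CC[C@@]2(C)CC[C@@H](C)[C@H](C)[C@@H]12 | target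

**Step count**
Total: 29 steps. Longest linear sequence: 18 steps (steps 1–12, then 24–29). The DE branch (steps 13–23, 11 steps) joins at step 24.

**Steps most likely to fail, with fallbacks**

Step 8 (key step). The cycloaddition may be too slow at a temperature the dienol silyl ether tolerates, or it may lose endo and facial selectivity because the trisubstituted enoate reacts only under forcing conditions. The fallback keeps the same ring-forming event but makes the dienophile an aldehyde. From 12, i-Bu2AlH (toluene, −78 °C) reduces the ester to the allylic alcohol triene F1, and MnO2 (CH2Cl2) oxidises it to the trienal F2. The enal should cyclise at a much lower temperature (toluene, 80–110 °C) through the same endo, tether-anti transition state to the octalin aldehyde F3. NaBH4 (MeOH, 0 °C) gives the octalin carbinol F4, and hydrogenation (H2, Rh/Al2O3, EtOAc) comes back to the route at 15.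

Step 14. Enamine formation from the α-branched aldehyde may be slow and the facial discrimination in the Michael addition may be low, so that C17 is formed with insufficient enantiomeric purity. The fallback is a racemic annulation followed by resolution. From 22, the pyrrolidine enamine is added to pent-1-en-3-one and cyclised with AcOH/NaOAc to the racemic enone ester F5. LiOH gives the racemic enone acid F6, and crystallisation with 1-phenylethylamine (the enantiomer for which the wanted salt is the less soluble one) gives the salt of the R acid F7. Acidification with aq. HCl comes back to the route at 26.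

Step 21. Hydrogen-atom delivery to the C20 radical may not discriminate well between the axial and equatorial faces, or hydrogen-atom transfer to the conjugated ester may compete. The fallback sets C20 through an epimerisable aldehyde. From 32, Wittig reaction with Ph3P=CHOMe (from MeOCH2PPh3Cl and KOt-Bu) gives the enol ether F8. Hydrolysis (aq. HCl, THF) and equilibration (K2CO3, MeOH) give the equatorial C30 aldehyde F9, trans to the C29 methyl. NaBH4 reduces it to the C30 carbinol F10, and MsCl/Et3N gives the mesylate F11. Excess LiEt3BH (THF, 0 °C → rt) then reduces C–OMs to the methyl group and the ester to the allylic alcohol in one operation, coming back to the route at 35.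

**Further compounds**
F1 | step 8 | allylic alcohol triene, (2E,6S,8E,10E)-6-(tert-butyldimethylsilyloxy)-3,7,7-trimethyl-11-(triethylsilyloxy)undeca-2,8,10-trien-1-ol | OC/C=C(\C)CC[C@H](O[Si](C)(C)C(C)(C)C)C(C)(C)/C=C/C=C/O[Si](CC)(CC)CC
F2 | step 8 | trienal, the corresponding (2E)-enal | O=C/C=C(\C)CC[C@H](O[Si](C)(C)C(C)(C)C)C(C)(C)/C=C/C=C/O[Si](CC)(CC)CC
F3 | step 8 | octalin aldehyde (as 13 with 9β-CHO) | CC[Si](CC)(CC)O[C@H]1C=C[C@H]2C(C)(C)[C@@H](O[Si](C)(C)C(C)(C)C)CC[C@]2(C)[C@H]1C=O
F4 | step 8 | octalin carbinol (as 13 with 9β-CH2OH) | CC[Si](CC)(CC)O[C@H]1C=C[C@H]2C(C)(C)[C@@H](O[Si](C)(C)C(C)(C)C)CC[C@]2(C)[C@H]1CO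
F5 | step 14 | racemic methyl 3-(1,3-dimethyl-4-oxocyclohex-2-en-1-yl)propanoate | O=C1CCC(C)(CCC(=O)OC)C=C1C
F6 | step 14 | racemic 3-(1,3-dimethyl-4-oxocyclohex-2-en-1-yl)propanoic acid | O=C1CCC(C)(CCC(=O)O)C=C1C
F7 | step 14 | 1-phenylethylammonium salt of the R acid 26 (amine drawn without its configuration) | O=C1CC[C@](C)(CCC(=O)[O-])C=C1C.CC([NH3+])c1ccccc1
F8 | step 21 | C20 methoxymethylene enoate (E/Z mixture) | COC(=O)C1=C(C)CC[C@@]2(C)CCC(=COC)[C@H](C)[C@@H]12
F9 | step 21 | C30 aldehyde, equatorial at C20 | COC(=O)C1=C(C)CC[C@@]2(C)CC[C@@H](C=O)[C@H](C)[C@@H]12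
F10 | step 21 | C30 carbinol | COC(=O)C1=C(C)CC[C@@]2(C)CC[C@@H](CO)[C@H](C)[C@@H]12
F11 | step 21 | C30 mesylate | COC(=O)C1=C(C)CC[C@@]2(C)CC[C@@H](COS(C)(=O)=O)[C@H](C)[C@@H]12
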